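The numbers in the tables are calculated from invented constants.

We decide to judge these flasks by a stoichiometric count first and by rates second.

the same everywhere: starting material 20 mM

|  | coupling partner | remark | time |
|---|---|---|---|
| gamma | 13 mM | run made earlier |  |
| delta | 41 mM | run made earlier |  |
| violet | 60.0 mM |  | 1.5 h |
| ochre | 20.0 mM |  | 1.5 h |

- gamma (time / min: double product / %, starting material / %): 15.0: 5.3, 48.4; 30.0: 5.9, 44.0; 50.0: 6.6, 42.8; 60.0: 7.6, 42.1
- delta (time / min: double product / %, starting material / %): 15.0: 40.1, 5.2; 30.0: 59.6, 1.9; 50.0: 71.6, 0; 60.0: 74.7, 0

(scatter of a reading: 0.5 percentage points)

1. which of these holds the largest part of the starting material at the end of violet (starting material / mono adduct / double product)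
2. which of these holds the largest part of the starting material at the end of ochre (starting material / mono adduct / double product)
3. double product at the end of violet, in percent of the starting material charged

- the analysis behind the earlier runs scatters by 0.5 percentage points, standard deviation

Starting material takes up coupling partner to give mono adduct, which takes up another to give double product; we count mono adduct as the remainder of the readings. Each addition spends one partner, so [coupling partner] − [mono adduct] − 2[starting material] keeps its charged value, 20.0 mM in violet. That value is the partner balance. Zero is the crossing: below it, partner is the limiting reagent of the double addition.

Take partner first. By hand, each mM adds one to the balance. From gamma to delta the balance goes from −27.0 mM to 1.00 mM, and double product at the last reading goes from 7.6% to 74.7%. Gamma's last reading leaves −0.100 mM of partner by the balance, which is zero within the scatter.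

Each mM of starting material takes two off the balance, but the earlier runs hold it at 20 mM, so they show nothing more. Ochre's balance is −20.0 mM. Once partner is spent there, [starting material] equals [double product]. Gamma's remainder, 50.3%, is its largest share, so we expect mono adduct on top in ochre.

Time leaves the balance alone. With starting material gone, we assume that the second addition runs one way, and on that assumption ln(([mono adduct] + balance)/[mono adduct]) grows linearly. Delta's last two readings give a read constant of 0.00182 /mM/min. Starting violet from the full charge as mono adduct, we reckon 1.93% mono adduct at the end, hence 98.1% double product.

The forecast names double product for violet at 97% and mono adduct for ochre, with the ground “M then decays against at least 20 mM of remaining partner”.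

    crystals ⇌ released group, rate k1*(cs1 - [released group]) while solid is left; crystals form when [released group] > cs1 (solubility = 17.0 mM, k = 0.890 /min)
    starting material + coupling partner → mono adduct + released group (k = 9.20 /M/min)
    coupling partner + mono adduct ⇌ double product + released group (K = 48.0, k = 2.50 /M/min)

The simulation gives double product on top in violet at 97.8%, and mono adduct on top in ochre at 62.6%. Violet's partner left less its mono adduct is 20.0 mM, the balance again. The forward half-life of its mono adduct, the way back not counted and other concentrations as charged, is 0.077 h, shorter than the 1.5 h run. The neighbour of violet charged with 36 mM of partner has a balance of −4.00 mM, and its end state returns −4.00 mM, with mono adduct at 31.2% and double product at 68.5%.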